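The target is cut at the bond between ring carbon C1 (the cyclohexane CH that carries the side chain) and the acyclic tertiary carbinol carbon C2′. C2′ bears two identical CH2OAc arms and is not stereogenic. It is therefore traced back to a symmetric, non-enolisable, highly electrophilic ketone, diethyl ketomalonate. C1 lies next to carbinol carbon C2, so with the ring bond C2–C3 opened it is the α-carbon of an acyclic aldehyde. An L-proline enamine aldol joins the twelve-carbon aldehyde to the ketone and sets C1 by catalyst control, independent of the remote quaternary C4. A carbonyl-ene closure then builds the ring, and both ester arms are reduced and acetylated together.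

Key step: step 5

Atom labels: ring C1 (CH bearing the side chain), C2 (CHOH), C3 (CH–isopropenyl), C4 (quaternary C with methyl and vinyl), C5 and C6 (CH2). C2′ is the tertiary carbinol carbon of the side chain.
Assumption: in step 3 the ligand enantiomer that gives the (S)-quaternary centre is used; both antipodes derive from commercial 1,2-diphenylethylenediamine.
Remark: C4 and C1 are set by two independent catalysts, so the minor sense of either event ends in a diastereomer of 15 that chromatography can remove.

Step 1
Reactants: 1 6-chlorohex-1-yne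
Product: 4 (E)-7-chloro-3-methylhept-2-en-1-ol, via alkenyldimethylalane 2 (not isolated), via lithium alanate 3 (not isolated)
Conditions: Me3Al (2 equiv), Cp2ZrCl2 (20 mol %), CH2Cl2, 0 °C to rt; volatiles off; n-BuLi, hexane–THF, 0 °C; (CH2O)n, rt; aq. HCl
Reagents that add atoms: trimethylaluminium C[Al](C)C; paraformaldehyde (as formaldehyde) C=O
Why: Zirconium-catalysed Negishi carboalumination adds methyl and aluminium syn and regioselectively across the terminal alkyne, and hydroxymethylation of the derived alanate proceeds with retention, which fixes the E trisubstituted alkene while the primary chloride stays inert.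

Step 2
Reactants: 4 (E)-7-chloro-3-methylhept-2-en-1-ol
Product: 5 diethyl [(2E)-7-chloro-3-methylhept-2-en-1-yl] phosphate
Conditions: (EtO)2P(O)Cl, Et3N, DMAP (cat.), CH2Cl2, 0 °C
Reagents that add atoms: diethyl chlorophosphate CCOP(=O)(Cl)OCC
Why: Routine O-phosphorylation of a primary allylic alcohol installs the leaving group needed for SN2′ substitution, and no stereocentre is involved.

Step 3
Reactants: 5 diethyl [(2E)-7-chloro-3-methylhept-2-en-1-yl] phosphate; 6 2-methylprop-1-enylmagnesium bromide
Product: 8 (4S)-8-chloro-4-ethenyl-2,4-dimethyloct-2-ene, via isobutenyldiethylalane 7 (not isolated)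
Conditions: 6, Et2AlCl, THF, 0 °C to rt; then 5, CuCl2·2H2O (5 mol %), chiral sulfonate-bearing NHC–Ag complex (2.5 mol %), THF, −15 °C; aq. HCl
Reagents that add atoms: none
Why: In this copper–NHC-catalysed enantioselective allylic substitution (SN2′) with an alkenylaluminium reagent, the sp2 group is transferred to the γ-carbon of the E-trisubstituted allylic phosphate, the chiral ligand selects the alkene face and so sets the quaternary centre (S), and the vinyl group is released in the same event.

Step 4
Reactants: 8 (4S)-8-chloro-4-ethenyl-2,4-dimethyloct-2-ene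
Product: 11 (5S)-5-ethenyl-5,7-dimethyloct-6-enal, via primary iodide 9 (not isolated), via alkoxysulfonium iodide 10 (not isolated)
Conditions: NaI, NaHCO3, DMSO, 110 °C
Reagents that add atoms: dimethyl sulfoxide CS(C)=O
Why: Finkelstein exchange followed by Kornblum oxidation (O-alkylation of DMSO, then base-induced loss of dimethyl sulfide) turns the primary halide directly into the aldehyde, and the non-epimerisable quaternary centre and the skipped diene are not affected.

Step 5
Reactants: 11 (5S)-5-ethenyl-5,7-dimethyloct-6-enal; 12 diethyl ketomalonate (diethyl 2-oxopropanedioate)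
Product: 14 diethyl 2-[(2S,5S)-5-ethenyl-5,7-dimethyl-1-oxooct-6-en-2-yl]-2-hydroxypropanedioate, via proline enamine 13 (not isolated)
Conditions: L-proline (30 mol %), 12 (1.2 equiv), CH2Cl2, rt, slow addition of 11
Reagents that add atoms: none
Why: L-Proline condenses with 11 to the E-enamine 13, whose carboxylic acid hydrogen-bonds to the central carbonyl of 12 and delivers it to one enamine face in a closed transition state, and hydrolysis of the iminium aldolate releases 14 and the catalyst. The closest known reaction type is the proline-catalysed direct aldol addition of unbranched aldehyde donors to diethyl ketomalonate. No ring is closed; one C–C bond (future ring C1 to C2′) and only one stereocentre are made, because C2′ carries two identical ester arms and stays non-stereogenic. The new centre (S in 14, the same spatial arrangement as 1R in the target) is controlled by the (S)-configured catalyst in the sense known for L-proline aldol and α-functionalisation reactions of aldehydes, not by the distant quaternary carbon, so the 1,4-relationship C1/C4, which a ring enolate could hardly control (methyl against vinyl), is fixed by the reagent. The step needs cross- over self-aldol selectivity, which is secured because 12 has no α-hydrogen, cannot act as donor and is far more electrophilic than 11, and because the adduct of so activated a ketone should not revert. The α-branched product should form an enamine only slowly, which protects the new centre from epimerisation.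

Step 6
Reactants: 14 diethyl 2-[(2S,5S)-5-ethenyl-5,7-dimethyl-1-oxooct-6-en-2-yl]-2-hydroxypropanedioate
Product: 15 diethyl 2-hydroxy-2-[(1R,2R,3S,4S)-4-ethenyl-2-hydroxy-4-methyl-3-(prop-1-en-2-yl)cyclohexyl]propanedioate
Conditions: ZnBr2 (1.5 equiv), CH2Cl2, 0 °C to rt
Reagents that add atoms: none
Why: In this Lewis-acid-promoted type I intramolecular carbonyl-ene reaction (citronellal-to-isopulegol type) the trisubstituted alkene attacks the zinc-bound aldehyde through a chair in which the bulky hydroxymalonate group at C1, the C2 oxygen and the developing isopropenyl group at C3 are equatorial and the C4 methyl is axial (an axial C2–O would clash with it), which sets 2R and 3S relative to C1 and C4, while the vinyl group has no allylic hydrogen and cannot compete as ene component.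

Step 7
Reactants: 15 diethyl 2-hydroxy-2-[(1R,2R,3S,4S)-4-ethenyl-2-hydroxy-4-methyl-3-(prop-1-en-2-yl)cyclohexyl]propanedioate
Product: 16 2-[(1R,2R,3S,4S)-4-ethenyl-2-hydroxy-4-methyl-3-(prop-1-en-2-yl)cyclohexyl]propane-1,2,3-triol
Conditions: LiAlH4 (5 equiv), THF, 0 °C to reflux; aqueous NaOH work-up
Reagents that add atoms: none
Why: Exhaustive LiAlH4 reduction converts both ester arms at once (two-directional, C2′ stays non-stereogenic) and would equally reduce any γ-lactone formed between the C2 hydroxyl and one ester, while the isolated alkenes and all four stereocentres are untouched.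

Step 8
Reactants: 16 2-[(1R,2R,3S,4S)-4-ethenyl-2-hydroxy-4-methyl-3-(prop-1-en-2-yl)cyclohexyl]propane-1,2,3-triol
Product: 17 2-[(1R,2R,3S,4S)-4-ethenyl-2-hydroxy-4-methyl-3-(prop-1-en-2-yl)cyclohexyl]-2-hydroxypropane-1,3-diyl diacetate (target)
Conditions: Ac2O (2.2 equiv), pyridine, CH2Cl2, 0 °C
Reagents that add atoms: acetic anhydride CC(=O)OC(C)=O
Why: In this sterically controlled acylation the two equivalent primary hydroxyls react much faster than the secondary C2 hydroxyl, which is flanked by two branched carbons, and the tertiary C2′ hydroxyl, so two equivalents of anhydride should stop at the 1,3-diacetate without touching a stereocentre.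

Compound list
1 | 6-chlorohex-1-yne | C#CCCCCCl | starting material
2 | [(1E)-6-chloro-2-methylhex-1-en-1-yl]dimethylaluminium | C[Al](C)/C=C(\C)CCCCCl | intermediate
3 | lithium butyl[(1E)-6-chloro-2-methylhex-1-en-1-yl]dimethylaluminate | [Li+].CCCC[Al-](C)(C)/C=C(\C)CCCCCl | intermediate
4 | (E)-7-chloro-3-methylhept-2-en-1-ol | OC/C=C(\C)CCCCCl | intermediate
5 | diethyl [(2E)-7-chloro-3-methylhept-2-en-1-yl] phosphate | CCOP(=O)(OCC)OC/C=C(\C)CCCCCl | intermediate
6 | 2-methylprop-1-enylmagnesium bromide | CC(C)=C[Mg]Br | starting material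
7 | diethyl(2-methylprop-1-en-1-yl)aluminium | CC[Al](CC)C=C(C)C | intermediate
8 | (4S)-8-chloro-4-ethenyl-2,4-dimethyloct-2-ene | C=C[C@](C)(CCCCCl)C=C(C)C | intermediate
9 | (4S)-4-ethenyl-8-iodo-2,4-dimethyloct-2-ene | C=C[C@](C)(CCCCI)C=C(C)C | intermediate
10 | {[(5S)-5-ethenyl-5,7-dimethyloct-6-en-1-yl]oxy}dimethylsulfonium iodide | C[S+](C)OCCCC[C@@](C)(C=C)C=C(C)C.[I-] | intermediate
11 | (5S)-5-ethenyl-5,7-dimethyloct-6-enal | C=C[C@](C)(CCCC=O)C=C(C)C | intermediate
12 | diethyl ketomalonate (diethyl 2-oxopropanedioate) | CCOC(=O)C(=O)C(=O)OCC | starting material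
13 | (2S)-1-[(1E,5S)-5-ethenyl-5,7-dimethylocta-1,6-dien-1-yl]pyrrolidine-2-carboxylic acid | OC(=O)[C@@H]1CCCN1/C=C/CC[C@@](C)(C=C)C=C(C)C | intermediate
14 | diethyl 2-[(2S,5S)-5-ethenyl-5,7-dimethyl-1-oxooct-6-en-2-yl]-2-hydroxypropanedioate | C=C[C@](C)(CC[C@H](C=O)C(O)(C(=O)OCC)C(=O)OCC)C=C(C)C | intermediate
15 | diethyl 2-hydroxy-2-[(1R,2R,3S,4S)-4-ethenyl-2-hydroxy-4-methyl-3-(prop-1-en-2-yl)cyclohexyl]propanedioate | C=C[C@]1(C)CC[C@@H](C(O)(C(=O)OCC)C(=O)OCC)[C@H](O)[C@H]1C(=C)C | intermediate
16 | 2-[(1R,2R,3S,4S)-4-ethenyl-2-hydroxy-4-methyl-3-(prop-1-en-2-yl)cyclohexyl]propane-1,2,3-triol | C=C[C@]1(C)CC[C@@H](C(O)(CO)CO)[C@H](O)[C@H]1C(=C)C | intermediate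
17 | 2-[(1R,2R,3S,4S)-4-ethenyl-2-hydroxy-4-methyl-3-(prop-1-en-2-yl)cyclohexyl]-2-hydroxypropane-1,3-diyl diacetate | C=C[C@]1(C)CC[C@@H](C(O)(COC(C)=O)COC(C)=O)[C@H](O)[C@H]1C(=C)C | target

Total step count: 8
Longest linear sequence: 8 steps (1 to 17)

Steps most likely to fail

Step 6 (ene closure).
- Risk: bond formation between two congested carbons, C2 next to the hydroxymalonate-bearing C1 and C3 next to the quaternary C4, may be slow. Retro-aldol cleavage of the β-hydroxy aldehyde, dehydration, or stepwise cationic Prins pathways with loss of facial control could then take over.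
- Fallback (sets out from 5, comes back at 15): the ene component is replaced by a more nucleophilic allylsilane, so that ring closure becomes an intramolecular Hosomi–Sakurai allylation. Zirconium-catalysed carboalumination of commercial trimethyl(prop-2-yn-1-yl)silane gives dimethyl[(1E)-2-methyl-3-(trimethylsilyl)prop-1-en-1-yl]aluminium F9. This reagent is used in the copper-catalysed allylic substitution of 5 to give trimethyl[(2E,4S)-8-chloro-4-ethenyl-2,4-dimethyloct-2-en-1-yl]silane F10. Kornblum oxidation gives (5S,6E)-5-ethenyl-5,7-dimethyl-8-(trimethylsilyl)oct-6-enal F11. The L-proline aldol with 12 gives diethyl 2-[(2S,5S,6E)-5-ethenyl-5,7-dimethyl-1-oxo-8-(trimethylsilyl)oct-6-en-2-yl]-2-hydroxypropanedioate F12. BF3·OEt2 in CH2Cl2 at −78 °C then closes the ring through the same chair with loss of silicon to give 15.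

Step 5 (key aldol).
- Risk: self-condensation of the unbranched aldehyde, incomplete face selection by the catalyst, or slow epimerisation of the new α-centre through renewed enamine formation may erode the outcome.
- Fallback (sets out from 11, comes back at 14): catalytic enamine activation is replaced by a stoichiometric chiral azaenolate. Condensation of 11 with (S)-1-amino-2-(methoxymethyl)pyrrolidine gives the (E)-hydrazone (1E,5S)-5-ethenyl-N-[(2S)-2-(methoxymethyl)pyrrolidin-1-yl]-5,7-dimethyloct-6-en-1-imine F7. Deprotonation with LDA in THF, addition of 12 at −100 to −78 °C and a cold quench give the hydroxymalonate hydrazone diethyl 2-hydroxy-2-[(1E,2R,5S)-5-ethenyl-1-{[(2S)-2-(methoxymethyl)pyrrolidin-1-yl]imino}-5,7-dimethyloct-6-en-2-yl]propanedioate F8. The sense of attack follows that of alkylations of such hydrazones. Cleavage with saturated aqueous oxalic acid in ether, which leaves the alkenes alone, gives 14.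

Step 3 (allylic substitution).
- Risk: the catalyst may discriminate poorly between methyl and chlorobutyl at the γ-carbon, and direct SN2 substitution or ethyl transfer from aluminium may compete.
- Fallback (sets out from 4, comes back at 8): the quaternary centre is made by chirality transfer from an epoxide.
  - Sharpless epoxidation of 4 (Ti(OiPr)4, L-(+)-diethyl tartrate, t-BuOOH) gives [(2S,3S)-3-(4-chlorobutyl)-3-methyloxiran-2-yl]methanol F1.
  - Silylation (TBSCl, imidazole) gives tert-butyl{[(2S,3S)-3-(4-chlorobutyl)-3-methyloxiran-2-yl]methoxy}dimethylsilane F2.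
  - A bulky methylaluminium bis(aryloxide) at −78 °C induces the semipinacol-type epoxide rearrangement, in which the siloxymethyl group migrates anti to the breaking tertiary C–O bond. This gives (2S)-2-{[(tert-butyldimethylsilyl)oxy]methyl}-6-chloro-2-methylhexanal F3.
  - Wittig reaction with isopropylidenetriphenylphosphorane gives tert-butyl{[(2R)-6-chloro-2-methyl-2-(2-methylprop-1-en-1-yl)hexyl]oxy}dimethylsilane F4.
  - TBAF gives (2R)-6-chloro-2-methyl-2-(2-methylprop-1-en-1-yl)hexan-1-ol F5.
  - Dess–Martin oxidation gives (2R)-6-chloro-2-methyl-2-(2-methylprop-1-en-1-yl)hexanal F6.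
  - Wittig methylenation gives 8.

Further compounds
F1 | step 3 | [(2S,3S)-3-(4-chlorobutyl)-3-methyloxiran-2-yl]methanol | OC[C@@H]1O[C@@]1(C)CCCCCl
F2 | step 3 | tert-butyl{[(2S,3S)-3-(4-chlorobutyl)-3-methyloxiran-2-yl]methoxy}dimethylsilane | CC(C)(C)[Si](C)(C)OC[C@@H]1O[C@@]1(C)CCCCCl
F3 | step 3 | (2S)-2-{[(tert-butyldimethylsilyl)oxy]methyl}-6-chloro-2-methylhexanal | CC(C)(C)[Si](C)(C)OC[C@](C)(CCCCCl)C=O
F4 | step 3 | tert-butyl{[(2R)-6-chloro-2-methyl-2-(2-methylprop-1-en-1-yl)hexyl]oxy}dimethylsilane | CC(C)(C)[Si](C)(C)OC[C@](C)(CCCCCl)C=C(C)C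
F5 | step 3 | (2R)-6-chloro-2-methyl-2-(2-methylprop-1-en-1-yl)hexan-1-ol | OC[C@](C)(CCCCCl)C=C(C)C
F6 | step 3 | (2R)-6-chloro-2-methyl-2-(2-methylprop-1-en-1-yl)hexanal | O=C[C@](C)(CCCCCl)C=C(C)C
F7 | step 5 | (1E,5S)-5-ethenyl-N-[(2S)-2-(methoxymethyl)pyrrolidin-1-yl]-5,7-dimethyloct-6-en-1-imine | C=C[C@](C)(CCC/C=N/N1CCC[C@H]1COC)C=C(C)C
F8 | step 5 | diethyl 2-hydroxy-2-[(1E,2R,5S)-5-ethenyl-1-{[(2S)-2-(methoxymethyl)pyrrolidin-1-yl]imino}-5,7-dimethyloct-6-en-2-yl]propanedioate | C=C[C@](C)(CC[C@H](/C=N/N1CCC[C@H]1COC)C(O)(C(=O)OCC)C(=O)OCC)C=C(C)C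
F9 | step 6 | dimethyl[(1E)-2-methyl-3-(trimethylsilyl)prop-1-en-1-yl]aluminium | C[Al](C)/C=C(\C)C[Si](C)(C)C
F10 | step 6 | trimethyl[(2E,4S)-8-chloro-4-ethenyl-2,4-dimethyloct-2-en-1-yl]silane | C=C[C@](C)(CCCCCl)/C=C(\C)C[Si](C)(C)C
F11 | step 6 | (5S,6E)-5-ethenyl-5,7-dimethyl-8-(trimethylsilyl)oct-6-enal | C=C[C@](C)(CCCC=O)/C=C(\C)C[Si](C)(C)C
F12 | step 6 | diethyl 2-[(2S,5S,6E)-5-ethenyl-5,7-dimethyl-1-oxo-8-(trimethylsilyl)oct-6-en-2-yl]-2-hydroxypropanedioate | C=C[C@](C)(CC[C@H](C=O)C(O)(C(=O)OCC)C(=O)OCC)/C=C(\C)C[Si](C)(C)C
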